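**Retrosynthetic overview** (target numbered as 3,7-dioxabicyclo[3.3.0]octan-2-one: C1 bridgehead α to C2=O, O3, C4 bearing the trihydroxyphenyl, C5 bridgehead, C6 H2, O7, C8 bearing the dihydroxyphenyl; 1S,4S,5R,8S, cis-fused, both aryl groups exo)
1. Target 27 ⇐ hydrogenolysis of the pentabenzyl ether 26.
2. 26 ⇐ O7–C6 bond: 5-exo-tet etherification of diol lactone 24 at the CH2 carbon (tetrahydrofuran ring closed last, no stereocentre touched).
3. 24 ⇐ O3–C2 bond: lactonisation of the C4 hydroxyl onto the imide of 21 with loss of the auxiliary (lactone ring closed first).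
4. 21 ⇐ C1–C8 bond: intermolecular Evans syn-aldol of imide 17 with 3,4-bis(benzyloxy)benzaldehyde (sets C1 and C8).
5. 17 ⇐ C4–C5 bond: intermolecular Evans syn-aldol of pentenoyl imide 6 with 3,4,5-tris(benzyloxy)benzaldehyde (sets C4 and C5); the imide C=O becomes C6 and the allyl group becomes C1–C2.

Assumption: the five phenols are carried as benzyl ethers; 3,4,5-trihydroxybenzaldehyde, 3,4-bis(benzyloxy)benzaldehyde, both enantiomers of 4-benzyl-1,3-oxazolidin-2-one, pent-4-enoyl chloride and 3,4-bis(benzyloxy)benzoyl chloride are bought.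

**Route**

Step 1
Reactants: 1 3,4,5-trihydroxybenzaldehyde
Product: 2 3,4,5-tris(benzyloxy)benzaldehyde
Conditions: BnBr (3.6 equiv), K2CO3, DMF, N2, 60 °C
Reagents that add atoms: benzyl bromide, BrCc1ccccc1
Why: Williamson ether synthesis in which the three phenoxides are benzylated by SN2 while the aldehyde is untouched and no stereocentre is involved.

Step 2
Reactants: 3 (S)-4-benzyl-1,3-oxazolidin-2-one; 4 pent-4-enoyl chloride
Product: 6 (S)-4-benzyl-3-(pent-4-enoyl)-1,3-oxazolidin-2-one, via N-lithio oxazolidinone 5 (not isolated)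
Conditions: n-BuLi, THF, −78 °C; then 4, −78 → 0 °C
Reagents that add atoms: n-butyllithium, [Li]CCCC (its lithium is held only in 5)
Why: N-acylation of the lithiated Evans oxazolidinone by an acid chloride is fast and clean at low temperature and leaves the auxiliary stereocentre untouched.

Step 3
Reactants: 6 (S)-4-benzyl-3-(pent-4-enoyl)-1,3-oxazolidin-2-one; 2 3,4,5-tris(benzyloxy)benzaldehyde
Product: 9 (S)-4-benzyl-3-[(2S)-2-[(S)-hydroxy[3,4,5-tris(benzyloxy)phenyl]methyl]pent-4-enoyl]-1,3-oxazolidin-2-one, via Z-dibutylboron enolate 7 (not isolated), via dibutylboron aldolate 8 (not isolated)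
Conditions: n-Bu2BOTf, i-Pr2NEt, CH2Cl2, 0 °C; 2, −78 → 0 °C; then pH 7 buffer, MeOH, 30% H2O2, 0 °C
Reagents that add atoms: di-n-butylboron triflate, CCCCB(CCCC)OS(=O)(=O)C(F)(F)F (its Bu2B group is held only in 7 and 8)
Why: Evans syn-aldol reaction in which the Z-boron enolate reacts through a closed Zimmerman–Traxler transition state with the oxazolidinone dipole opposed to the enolate oxygen, so the aldehyde adds to the enolate face away from the auxiliary benzyl group and gives the (2S, carbinol S) syn adduct that fixes C5 and C4 of the target.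

Step 4
Reactants: 9 (S)-4-benzyl-3-[(2S)-2-[(S)-hydroxy[3,4,5-tris(benzyloxy)phenyl]methyl]pent-4-enoyl]-1,3-oxazolidin-2-one
Product: 10 (1S,2R)-2-(prop-2-en-1-yl)-1-[3,4,5-tris(benzyloxy)phenyl]propane-1,3-diol
Conditions: LiBH4, MeOH (1 equiv), THF, 0 °C
Reagents that add atoms: none
Why: Reductive cleavage of the Evans imide by hydride attack on the exocyclic carbonyl gives the primary alcohol that becomes C6 and returns the auxiliary without disturbing either stereocentre (the descriptor at C5 changes from S to R only because the CIP priorities change).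

Step 5
Reactants: 10 (1S,2R)-2-(prop-2-en-1-yl)-1-[3,4,5-tris(benzyloxy)phenyl]propane-1,3-diol
Product: 11 (1S,2R)-2-[(tert-butyldiphenylsilyloxy)methyl]-1-[3,4,5-tris(benzyloxy)phenyl]pent-4-en-1-ol
Conditions: TBDPSCl (1.05 equiv), imidazole, CH2Cl2, 0 °C
Reagents that add atoms: tert-butyl(chloro)diphenylsilane, CC(C)(C)[Si](Cl)(c1ccccc1)c1ccccc1
Why: Silyl ether formation with the bulky TBDPSCl is highly selective for the unhindered primary hydroxyl over the hindered secondary benzylic one.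

Step 6
Reactants: 11 (1S,2R)-2-[(tert-butyldiphenylsilyloxy)methyl]-1-[3,4,5-tris(benzyloxy)phenyl]pent-4-en-1-ol
Product: 12 (1S,2R)-2-[(tert-butyldiphenylsilyloxy)methyl]-1-(triethylsilyloxy)-1-[3,4,5-tris(benzyloxy)phenyl]pent-4-ene
Conditions: TESOTf, 2,6-lutidine, CH2Cl2, −78 → 0 °C
Reagents that add atoms: triethylsilyl triflate, CC[Si](CC)(CC)OS(=O)(=O)C(F)(F)F
Why: Silylation of the remaining secondary benzylic alcohol with the reactive silyl triflate installs a triethylsilyl ether that can later be removed by mild acid in the presence of the TBDPS ether.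

Step 7
Reactants: 12 (1S,2R)-2-[(tert-butyldiphenylsilyloxy)methyl]-1-(triethylsilyloxy)-1-[3,4,5-tris(benzyloxy)phenyl]pent-4-ene
Product: 14 (3R,4S)-3-[(tert-butyldiphenylsilyloxy)methyl]-4-(triethylsilyloxy)-4-[3,4,5-tris(benzyloxy)phenyl]butanal, via vicinal diol 13 (not isolated)
Conditions: OsO4 (2 mol %), NaIO4, 2,6-lutidine, dioxane/H2O 3:1, rt
Reagents that add atoms: osmium tetroxide, O=[Os](=O)(=O)=O (catalytic, transfers the oxygen), turned over by sodium periodate, [Na+].[O-]I(=O)(=O)=O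
Why: Lemieux–Johnson oxidation (dihydroxylation then periodate glycol cleavage) shortens the terminal alkene to the aldehyde under buffered conditions that spare silyl ethers, benzyl ethers and the electron-rich arene.

Step 8
Reactants: 14 (3R,4S)-3-[(tert-butyldiphenylsilyloxy)methyl]-4-(triethylsilyloxy)-4-[3,4,5-tris(benzyloxy)phenyl]butanal
Product: 15 (3R,4S)-3-[(tert-butyldiphenylsilyloxy)methyl]-4-(triethylsilyloxy)-4-[3,4,5-tris(benzyloxy)phenyl]butanoic acid
Conditions: NaClO2, NaH2PO4, 2-methyl-2-butene, t-BuOH/H2O, 0 °C → rt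
Reagents that add atoms: sodium chlorite, [Na+].[O-]Cl=O
Why: Pinnick oxidation converts the aldehyde to the acid at buffered pH with 2-methyl-2-butene scavenging HOCl, so the silyl ethers and the electron-rich ring survive and there is no epimerisable α-stereocentre.

Step 9
Reactants: 15 (3R,4S)-3-[(tert-butyldiphenylsilyloxy)methyl]-4-(triethylsilyloxy)-4-[3,4,5-tris(benzyloxy)phenyl]butanoic acid; 3 (S)-4-benzyl-1,3-oxazolidin-2-one
Product: 17 (S)-4-benzyl-3-[(3R,4S)-3-[(tert-butyldiphenylsilyloxy)methyl]-4-(triethylsilyloxy)-4-[3,4,5-tris(benzyloxy)phenyl]butanoyl]-1,3-oxazolidin-2-one, via mixed pivalic anhydride 16 (not isolated)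
Conditions: PivCl, Et3N, THF, −20 °C; then 3, LiCl, −20 °C → rt
Reagents that add atoms: pivaloyl chloride, CC(C)(C)C(=O)Cl (its acyl group is held only in 16)
Why: Mixed-anhydride N-acylation of the oxazolidinone occurs at the less hindered carbonyl of the anhydride and places the (S)-auxiliary next to the CH2 that will become C1.

Step 10
Reactants: 17 (S)-4-benzyl-3-[(3R,4S)-3-[(tert-butyldiphenylsilyloxy)methyl]-4-(triethylsilyloxy)-4-[3,4,5-tris(benzyloxy)phenyl]butanoyl]-1,3-oxazolidin-2-one; 18 3,4-bis(benzyloxy)benzaldehyde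
Product: 21 (S)-4-benzyl-3-[(2S,3R,4S)-2-[(S)-[3,4-bis(benzyloxy)phenyl](hydroxy)methyl]-3-[(tert-butyldiphenylsilyloxy)methyl]-4-(triethylsilyloxy)-4-[3,4,5-tris(benzyloxy)phenyl]butanoyl]-1,3-oxazolidin-2-one, via Z-dibutylboron enolate 19 (not isolated), via dibutylboron aldolate 20 (not isolated)
Conditions: n-Bu2BOTf, i-Pr2NEt, CH2Cl2, 0 °C; 18, −78 → 0 °C; then pH 7 buffer, MeOH, 30% H2O2, 0 °C
Reagents that add atoms: di-n-butylboron triflate, CCCCB(CCCC)OS(=O)(=O)C(F)(F)F (its Bu2B group is held only in 19 and 20)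
Why: Second Evans syn-aldol reaction in which auxiliary control through the Zimmerman–Traxler transition state overrides the weak bias of the β-stereocentre and gives the (2S, carbinol S) syn adduct, fixing C1 and C8 and thereby the cis relationship of the C1 and C5 hydrogens needed for the ring fusion.

Step 11
Reactants: 21 (S)-4-benzyl-3-[(2S,3R,4S)-2-[(S)-[3,4-bis(benzyloxy)phenyl](hydroxy)methyl]-3-[(tert-butyldiphenylsilyloxy)methyl]-4-(triethylsilyloxy)-4-[3,4,5-tris(benzyloxy)phenyl]butanoyl]-1,3-oxazolidin-2-one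
Product: 23 (3S,4R,5S)-3-[(S)-[3,4-bis(benzyloxy)phenyl](hydroxy)methyl]-4-[(tert-butyldiphenylsilyloxy)methyl]-5-[3,4,5-tris(benzyloxy)phenyl]oxolan-2-one, via hydroxy imide 22 (not isolated)
Conditions: PPTS (0.2 equiv), MeOH/CH2Cl2 1:1, 0 °C → rt; then Et3N, DMAP (cat.), CH2Cl2, rt
Reagents that add atoms: none
Why: Mild acid methanolysis removes the triethylsilyl ether selectively because the TBDPS ether is orders of magnitude more acid-stable, and the freed C4 hydroxyl attacks the activated imide carbonyl in a 5-exo-trig lactonisation that expels the auxiliary and leaves all four stereocentres unchanged.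

Step 12
Reactants: 23 (3S,4R,5S)-3-[(S)-[3,4-bis(benzyloxy)phenyl](hydroxy)methyl]-4-[(tert-butyldiphenylsilyloxy)methyl]-5-[3,4,5-tris(benzyloxy)phenyl]oxolan-2-one
Product: 24 (3S,4R,5S)-3-[(S)-[3,4-bis(benzyloxy)phenyl](hydroxy)methyl]-4-(hydroxymethyl)-5-[3,4,5-tris(benzyloxy)phenyl]oxolan-2-one
Conditions: HF·pyridine, pyridine, THF, 0 °C → rt
Reagents that add atoms: none
Why: Fluoride cleavage of the primary TBDPS ether with buffered HF·pyridine leaves the lactone, the benzylic alcohol and the benzyl ethers intact and avoids the alkoxide that could cause translactonisation or retro-aldol.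

Step 13
Reactants: 24 (3S,4R,5S)-3-[(S)-[3,4-bis(benzyloxy)phenyl](hydroxy)methyl]-4-(hydroxymethyl)-5-[3,4,5-tris(benzyloxy)phenyl]oxolan-2-one
Product: 26 (1S,4S,5R,8S)-8-[3,4-bis(benzyloxy)phenyl]-4-[3,4,5-tris(benzyloxy)phenyl]-3,7-dioxabicyclo[3.3.0]octan-2-one, via primary mesylate 25 (not isolated)
Conditions: MsCl (1.1 equiv), pyridine, CH2Cl2, 0 °C → rt, then 40 °C
Reagents that add atoms: methanesulfonyl chloride, CS(=O)(=O)Cl (its mesyl group is held only in 25)
Why: Selective mesylation of the unhindered primary alcohol is followed by an intramolecular Williamson-type etherification (5-exo-tet SN2 by the C8 hydroxyl at the CH2 carbon) that closes the tetrahydrofuran cis-fused to the lactone without touching any stereocentre, so the C8 aryl group ends up exo.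

Step 14
Reactants: 26 (1S,4S,5R,8S)-8-[3,4-bis(benzyloxy)phenyl]-4-[3,4,5-tris(benzyloxy)phenyl]-3,7-dioxabicyclo[3.3.0]octan-2-one
Product: 27 (1S,4S,5R,8S)-8-(3,4-dihydroxyphenyl)-4-(3,4,5-trihydroxyphenyl)-3,7-dioxabicyclo[3.3.0]octan-2-one
Conditions: H2 (1 atm), 10% Pd/C, THF/EtOAc 1:1, rt
Reagents that add atoms: none
Why: Catalytic hydrogenolysis cleaves the five aryl benzyl ethers much faster than the benzylic lactone and ether C–O bonds in a neutral aprotic solvent and frees the air-sensitive catechol and pyrogallol units under reducing conditions with no stereocentre affected.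

**Compound list**
1 | 3,4,5-trihydroxybenzaldehyde | O=Cc1cc(O)c(O)c(O)c1 | starting material
2 | 3,4,5-tris(benzyloxy)benzaldehyde | O=Cc1cc(OCc2ccccc2)c(OCc2ccccc2)c(OCc2ccccc2)c1 | intermediate
3 | (S)-4-benzyl-1,3-oxazolidin-2-one | O=C1N[C@@H](Cc2ccccc2)CO1 | starting material
4 | pent-4-enoyl chloride | C=CCCC(=O)Cl | starting material
5 | N-lithio (S)-4-benzyl-1,3-oxazolidin-2-one | [Li]N1[C@@H](Cc2ccccc2)COC1=O | intermediate (not isolated)
6 | (S)-4-benzyl-3-(pent-4-enoyl)-1,3-oxazolidin-2-one | C=CCCC(=O)N1[C@@H](Cc2ccccc2)COC1=O | intermediate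
7 | (Z)-dibutylboron enolate of 6 | C=CC/C=C(\OB(CCCC)CCCC)N1[C@@H](Cc2ccccc2)COC1=O | intermediate (not isolated)
8 | O-dibutylboryl aldolate of 9 | C=CC[C@@H]([C@H](OB(CCCC)CCCC)c1cc(OCc2ccccc2)c(OCc2ccccc2)c(OCc2ccccc2)c1)C(=O)N1[C@@H](Cc2ccccc2)COC1=O | intermediate (not isolated)
9 | (S)-4-benzyl-3-[(2S)-2-[(S)-hydroxy[3,4,5-tris(benzyloxy)phenyl]methyl]pent-4-enoyl]-1,3-oxazolidin-2-one | C=CC[C@@H]([C@H](O)c1cc(OCc2ccccc2)c(OCc2ccccc2)c(OCc2ccccc2)c1)C(=O)N1[C@@H](Cc2ccccc2)COC1=O | intermediate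
10 | (1S,2R)-2-(prop-2-en-1-yl)-1-[3,4,5-tris(benzyloxy)phenyl]propane-1,3-diol | C=CC[C@@H]([C@H](O)c1cc(OCc2ccccc2)c(OCc2ccccc2)c(OCc2ccccc2)c1)CO | intermediate
11 | (1S,2R)-2-[(tert-butyldiphenylsilyloxy)methyl]-1-[3,4,5-tris(benzyloxy)phenyl]pent-4-en-1-ol | C=CC[C@@H]([C@H](O)c1cc(OCc2ccccc2)c(OCc2ccccc2)c(OCc2ccccc2)c1)CO[Si](c1ccccc1)(c1ccccc1)C(C)(C)C | intermediate
12 | (1S,2R)-2-[(tert-butyldiphenylsilyloxy)methyl]-1-(triethylsilyloxy)-1-[3,4,5-tris(benzyloxy)phenyl]pent-4-ene | C=CC[C@@H]([C@H](O[Si](CC)(CC)CC)c1cc(OCc2ccccc2)c(OCc2ccccc2)c(OCc2ccccc2)c1)CO[Si](c1ccccc1)(c1ccccc1)C(C)(C)C | intermediate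
13 | (4R,5S)-4-[(tert-butyldiphenylsilyloxy)methyl]-5-(triethylsilyloxy)-5-[3,4,5-tris(benzyloxy)phenyl]pentane-1,2-diol (C2 epimers) | OCC(O)C[C@@H]([C@H](O[Si](CC)(CC)CC)c1cc(OCc2ccccc2)c(OCc2ccccc2)c(OCc2ccccc2)c1)CO[Si](c1ccccc1)(c1ccccc1)C(C)(C)C | intermediate (not isolated)
14 | (3R,4S)-3-[(tert-butyldiphenylsilyloxy)methyl]-4-(triethylsilyloxy)-4-[3,4,5-tris(benzyloxy)phenyl]butanal | O=CC[C@@H]([C@H](O[Si](CC)(CC)CC)c1cc(OCc2ccccc2)c(OCc2ccccc2)c(OCc2ccccc2)c1)CO[Si](c1ccccc1)(c1ccccc1)C(C)(C)C | intermediate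
15 | (3R,4S)-3-[(tert-butyldiphenylsilyloxy)methyl]-4-(triethylsilyloxy)-4-[3,4,5-tris(benzyloxy)phenyl]butanoic acid | OC(=O)C[C@@H]([C@H](O[Si](CC)(CC)CC)c1cc(OCc2ccccc2)c(OCc2ccccc2)c(OCc2ccccc2)c1)CO[Si](c1ccccc1)(c1ccccc1)C(C)(C)C | intermediate
16 | mixed pivalic anhydride of 15 | CC(C)(C)C(=O)OC(=O)C[C@@H]([C@H](O[Si](CC)(CC)CC)c1cc(OCc2ccccc2)c(OCc2ccccc2)c(OCc2ccccc2)c1)CO[Si](c1ccccc1)(c1ccccc1)C(C)(C)C | intermediate (not isolated)
17 | (S)-4-benzyl-3-[(3R,4S)-3-[(tert-butyldiphenylsilyloxy)methyl]-4-(triethylsilyloxy)-4-[3,4,5-tris(benzyloxy)phenyl]butanoyl]-1,3-oxazolidin-2-one | O=C(C[C@@H]([C@H](O[Si](CC)(CC)CC)c1cc(OCc2ccccc2)c(OCc2ccccc2)c(OCc2ccccc2)c1)CO[Si](c1ccccc1)(c1ccccc1)C(C)(C)C)N1[C@@H](Cc2ccccc2)COC1=O | intermediate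
18 | 3,4-bis(benzyloxy)benzaldehyde | O=Cc1ccc(OCc2ccccc2)c(OCc2ccccc2)c1 | starting material
19 | (Z)-dibutylboron enolate of 17 | CCCCB(CCCC)O/C(N1[C@@H](Cc2ccccc2)COC1=O)=C\[C@@H]([C@H](O[Si](CC)(CC)CC)c1cc(OCc2ccccc2)c(OCc2ccccc2)c(OCc2ccccc2)c1)CO[Si](c1ccccc1)(c1ccccc1)C(C)(C)C | intermediate (not isolated)
20 | O-dibutylboryl aldolate of 21 | CCCCB(CCCC)O[C@H](c1ccc(OCc2ccccc2)c(OCc2ccccc2)c1)[C@@H](C(=O)N1[C@@H](Cc2ccccc2)COC1=O)[C@H](CO[Si](c1ccccc1)(c1ccccc1)C(C)(C)C)[C@H](O[Si](CC)(CC)CC)c1cc(OCc2ccccc2)c(OCc2ccccc2)c(OCc2ccccc2)c1 | intermediate (not isolated)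
21 | (S)-4-benzyl-3-[(2S,3R,4S)-2-[(S)-[3,4-bis(benzyloxy)phenyl](hydroxy)methyl]-3-[(tert-butyldiphenylsilyloxy)methyl]-4-(triethylsilyloxy)-4-[3,4,5-tris(benzyloxy)phenyl]butanoyl]-1,3-oxazolidin-2-one | O[C@H](c1ccc(OCc2ccccc2)c(OCc2ccccc2)c1)[C@@H](C(=O)N1[C@@H](Cc2ccccc2)COC1=O)[C@H](CO[Si](c1ccccc1)(c1ccccc1)C(C)(C)C)[C@H](O[Si](CC)(CC)CC)c1cc(OCc2ccccc2)c(OCc2ccccc2)c(OCc2ccccc2)c1 | intermediate
22 | 4-hydroxy analogue of 21 (triethylsilyl group removed) | O[C@H](c1ccc(OCc2ccccc2)c(OCc2ccccc2)c1)[C@@H](C(=O)N1[C@@H](Cc2ccccc2)COC1=O)[C@H](CO[Si](c1ccccc1)(c1ccccc1)C(C)(C)C)[C@H](O)c1cc(OCc2ccccc2)c(OCc2ccccc2)c(OCc2ccccc2)c1 | intermediate (not isolated)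
23 | (3S,4R,5S)-3-[(S)-[3,4-bis(benzyloxy)phenyl](hydroxy)methyl]-4-[(tert-butyldiphenylsilyloxy)methyl]-5-[3,4,5-tris(benzyloxy)phenyl]oxolan-2-one | O=C1O[C@H](c2cc(OCc3ccccc3)c(OCc3ccccc3)c(OCc3ccccc3)c2)[C@@H](CO[Si](c2ccccc2)(c2ccccc2)C(C)(C)C)[C@H]1[C@H](O)c1ccc(OCc2ccccc2)c(OCc2ccccc2)c1 | intermediate
24 | (3S,4R,5S)-3-[(S)-[3,4-bis(benzyloxy)phenyl](hydroxy)methyl]-4-(hydroxymethyl)-5-[3,4,5-tris(benzyloxy)phenyl]oxolan-2-one | O=C1O[C@H](c2cc(OCc3ccccc3)c(OCc3ccccc3)c(OCc3ccccc3)c2)[C@@H](CO)[C@H]1[C@H](O)c1ccc(OCc2ccccc2)c(OCc2ccccc2)c1 | intermediate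
25 | primary methanesulfonate of 24 | O=C1O[C@H](c2cc(OCc3ccccc3)c(OCc3ccccc3)c(OCc3ccccc3)c2)[C@@H](COS(C)(=O)=O)[C@H]1[C@H](O)c1ccc(OCc2ccccc2)c(OCc2ccccc2)c1 | intermediate (not isolated)
26 | (1S,4S,5R,8S)-8-[3,4-bis(benzyloxy)phenyl]-4-[3,4,5-tris(benzyloxy)phenyl]-3,7-dioxabicyclo[3.3.0]octan-2-one | O=C1O[C@H](c2cc(OCc3ccccc3)c(OCc3ccccc3)c(OCc3ccccc3)c2)[C@H]2CO[C@H](c3ccc(OCc4ccccc4)c(OCc4ccccc4)c3)[C@@H]12 | intermediate
27 | (1S,4S,5R,8S)-8-(3,4-dihydroxyphenyl)-4-(3,4,5-trihydroxyphenyl)-3,7-dioxabicyclo[3.3.0]octan-2-one (CNP0290035.1) | O=C1O[C@H](c2cc(O)c(O)c(O)c2)[C@H]2CO[C@H](c3ccc(O)c(O)c3)[C@@H]12 | target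

**Step count and risks**

Total steps: 14. Longest linear sequence: 13 steps (steps 2–14 from 3 and 4; the branch through step 1 joins at step 3 and is equally long).

Three steps most likely to fail:

Step 10. The β-branched, heavily substituted imide 17 must react with an electron-rich and therefore sluggish aldehyde, so conversion or diastereoselectivity may be poor. The fallback makes the same C1–C8 bond by an Evans C-acylation (crossed Claisen-type) followed by chelation-controlled reduction. It sets out from acid 15, which is coupled through mixed anhydride 16 with (R)-4-benzyl-1,3-oxazolidin-2-one to give the (R)-auxiliary imide F1. Deprotonation with LDA (THF, −78 °C) and addition of 3,4-bis(benzyloxy)benzoyl chloride gives the β-keto imide F2. The acyl chloride attacks the lithium-chelated Z-enolate anti to the auxiliary benzyl group, which with the (R)-auxiliary gives the same C1 configuration as the boron aldol of the (S)-auxiliary, and allylic strain protects the α-hydrogen from epimerisation. Zn(BH4)2 (CH2Cl2/Et2O, −20 °C) then reduces the zinc-chelated ketone from the face anti to the α-substituent to give the syn β-hydroxy imide F3, which differs from 21 only in the auxiliary. The step-11 conditions convert F3 into the hydroxy imide F4, which lactonises with loss of the (R)-auxiliary, and the fallback comes back to the route at 23.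

Step 13. The primary alcohol must be sulfonylated in the presence of an electron-rich secondary benzylic β-hydroxy lactone, and bis-sulfonylation or dehydration to the α-arylidene lactone would divert material. The fallback reverses the polarity of the ring closure. It sets out from diol 24, which is treated with catalytic camphorsulfonic acid (CH2Cl2, 4 Å sieves, rt) so that the C8 benzylic alcohol ionises to a stabilised benzylic cation that is captured by the primary hydroxyl. The closure is reversible and should settle the aryl group in the less hindered exo position trans to the lactone carbonyl carbon, so the original C8 configuration no longer matters. It comes back to the route at 26 and makes no new compound F0.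

Step 14. Five benzyl ethers must be hydrogenolysed without cleaving the two benzylic C–O bonds of the bicycle (lactone C4–O3 and ether C8–O7), and over-reduction would open a ring. The fallback is a non-reductive Lewis-acid debenzylation. It sets out from 26, which is treated with BCl3 and pentamethylbenzene as benzyl-cation scavenger (CH2Cl2, −78 °C, MeOH quench), and it comes back to the route at the target 27, making no new compound F0.

**Further compounds**
F1 | step 10 | (R)-4-benzyl-3-[(3R,4S)-3-[(tert-butyldiphenylsilyloxy)methyl]-4-(triethylsilyloxy)-4-[3,4,5-tris(benzyloxy)phenyl]butanoyl]-1,3-oxazolidin-2-one | O=C(C[C@@H]([C@H](O[Si](CC)(CC)CC)c1cc(OCc2ccccc2)c(OCc2ccccc2)c(OCc2ccccc2)c1)CO[Si](c1ccccc1)(c1ccccc1)C(C)(C)C)N1[C@H](Cc2ccccc2)COC1=O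
F2 | step 10 | (R)-4-benzyl-3-[(2S,3R,4S)-2-[3,4-bis(benzyloxy)benzoyl]-3-[(tert-butyldiphenylsilyloxy)methyl]-4-(triethylsilyloxy)-4-[3,4,5-tris(benzyloxy)phenyl]butanoyl]-1,3-oxazolidin-2-one | O=C(c1ccc(OCc2ccccc2)c(OCc2ccccc2)c1)[C@@H](C(=O)N1[C@H](Cc2ccccc2)COC1=O)[C@H](CO[Si](c1ccccc1)(c1ccccc1)C(C)(C)C)[C@H](O[Si](CC)(CC)CC)c1cc(OCc2ccccc2)c(OCc2ccccc2)c(OCc2ccccc2)c1
F3 | step 10 | (R)-4-benzyl-3-[(2S,3R,4S)-2-[(S)-[3,4-bis(benzyloxy)phenyl](hydroxy)methyl]-3-[(tert-butyldiphenylsilyloxy)methyl]-4-(triethylsilyloxy)-4-[3,4,5-tris(benzyloxy)phenyl]butanoyl]-1,3-oxazolidin-2-one | O[C@H](c1ccc(OCc2ccccc2)c(OCc2ccccc2)c1)[C@@H](C(=O)N1[C@H](Cc2ccccc2)COC1=O)[C@H](CO[Si](c1ccccc1)(c1ccccc1)C(C)(C)C)[C@H](O[Si](CC)(CC)CC)c1cc(OCc2ccccc2)c(OCc2ccccc2)c(OCc2ccccc2)c1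
F4 | step 10 | 4-hydroxy analogue of F3 (triethylsilyl group removed, not isolated) | O[C@H](c1ccc(OCc2ccccc2)c(OCc2ccccc2)c1)[C@@H](C(=O)N1[C@H](Cc2ccccc2)COC1=O)[C@H](CO[Si](c1ccccc1)(c1ccccc1)C(C)(C)C)[C@H](O)c1cc(OCc2ccccc2)c(OCc2ccccc2)c(OCc2ccccc2)c1
F0 | step 13 | none | none
F0 | step 14 | none | none
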